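**Retrosynthetic overview**

1. Target 30 ⇐ prenyl ester 29: the last step moves the prenyl group from the side-chain ester oxygen to C6 (palladium, tethered delivery), which dearomatises ring A and sets the quaternary centre from C10.
2. 29 ⇐ lactone 27 ⇐ aryl iodide 14 + alkyl iodide 24 (B-alkyl Suzuki); 24 ⇐ (R)-but-3-en-2-ol by Johnson–Claisen chirality transfer.
3. Ring C (lactone, C10) ⇐ epoxy-arene cyclisation of the 7-O-glycidate of chromanone 8, then removal of the C9 oxygen.
4. Ring B (cis-2,3-dimethylchromanone) ⇐ Mitsunobu closure of aryl ketone 7 ⇐ photo-Fries rearrangement of aryl ester 5 (photochemical aryl–acyl bond formation) ⇐ phloroglucinol + anti-hydroxy acid 3 (Fráter–Seebach).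
5. Ring order: ring A is bought, then ring B, then ring C (opened again in step 18); ring A is dearomatised last.

Assumption: 30 is handled as the drawn enol tautomer of the free acid, and methyl (R)-3-hydroxybutanoate, potassium (2S,3R)-3-phenylglycidate and (R)-but-3-en-2-ol are taken as purchasable single enantiomers.

Numbering used below for the tricyclic lactones: pyrano[2,3-f]chromene, O1–C2–C3–C4 = chromanone ring B, O7–C8–C9–C10 = lactone ring C, C5 and C6 on ring A.

**Step 1**
Reactants: 1 methyl (3R)-3-hydroxybutanoate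
Product: 2 methyl (2R,3R)-3-hydroxy-2-methylbutanoate
Conditions: LiN(iPr)2 (2.2 equiv), THF, −78 → −20 °C; MeI, −78 → 0 °C
Reagents that add atoms: iodomethane (CI)
Why: Fráter–Seebach alkylation: the chelated lithium alkoxide–enolate dianion is methylated anti to the C3 substituent, so the purchased C3 centre sets C2 (anti, 2R,3R).

**Step 2**
Reactants: 2 methyl (2R,3R)-3-hydroxy-2-methylbutanoate
Product: 3 (2R,3R)-3-hydroxy-2-methylbutanoic acid
Conditions: LiOH, THF–H2O, 0 °C; then 1 M HCl
Reagents that add atoms: lithium hydroxide ([Li+].[OH-])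
Why: Mild saponification of the methyl ester leaves both stereocentres untouched.

**Step 3**
Reactants: 3 (2R,3R)-3-hydroxy-2-methylbutanoic acid; 4 benzene-1,3,5-triol
Product: 5 3,5-dihydroxyphenyl (2R,3R)-3-hydroxy-2-methylbutanoate
Conditions: 4 (4 equiv), N,N'-diisopropylcarbodiimide, DMAP (5 mol %), THF, 0 °C
Reagents that add atoms: none
Why: Steglich-type carbodiimide esterification; the excess triol gives the mono-aryl ester and the phenol outcompetes the hindered secondary alcohol of 3.

**Step 4**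
Reactants: 5 3,5-dihydroxyphenyl (2R,3R)-3-hydroxy-2-methylbutanoate
Product: 6 (2R,3R)-3-hydroxy-2-methyl-1-(2,4,6-trihydroxyphenyl)butan-1-one
Conditions: hν (254 nm, quartz), degassed MeCN, 20 °C
Reagents that add atoms: none
Why: Photo-Fries rearrangement: homolysis of the aryl ester C–O bond and in-cage recombination of the acyl and phenoxyl radicals at an ortho or para carbon (all equivalent in phloroglucinol) forms the aryl–acyl bond under neutral conditions, so the anti-aldol stereodiad is neither epimerised nor eliminated.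

**Step 5**
Reactants: 6 (2R,3R)-3-hydroxy-2-methyl-1-(2,4,6-trihydroxyphenyl)butan-1-one
Product: 7 (2R,3R)-3-hydroxy-2-methyl-1-(2,4,6-trihydroxy-3-iodophenyl)butan-1-one
Conditions: N-iodosuccinimide (1.0 equiv), MeCN, −20 °C, dark
Reagents that add atoms: N-iodosuccinimide (O=C1CCC(=O)N1I)
Why: Electrophilic aromatic iodination of the symmetrical acylphloroglucinol, whose two free ring positions are equivalent, gives a single mono-iodide.

**Step 6**
Reactants: 7 (2R,3R)-3-hydroxy-2-methyl-1-(2,4,6-trihydroxy-3-iodophenyl)butan-1-one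
Product: 8 (2S,3R)-5,7-dihydroxy-6-iodo-2,3-dimethylchroman-4-one
Conditions: PPh3, diisopropyl azodicarboxylate, THF (0.01 M), 0 → 20 °C
Reagents that add atoms: none
Why: Intramolecular Mitsunobu etherification closes ring B with SN2 inversion at the carbinol carbon (3R → 2S, giving the cis-2,3-dimethyl pattern) and should use the hydroxyl remote from iodine, because the ketone is chelated to the more acidic iodine-flanked hydroxyl, which is also the hindered one.

**Step 7**
Reactants: 8 (2S,3R)-5,7-dihydroxy-6-iodo-2,3-dimethylchroman-4-one; 9 potassium (2S,3R)-3-phenyloxirane-2-carboxylate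
Product: 11 (2S,3R)-5-hydroxy-6-iodo-2,3-dimethyl-4-oxochroman-7-yl (2S,3R)-3-phenyloxirane-2-carboxylate, via mixed pivalic anhydride 10 (not isolated)
Conditions: 9, t-BuCOCl, THF, −20 °C; then 8, Et3N, DMAP (10 mol %), −20 → 0 °C
Reagents that add atoms: none
Why: Mixed-anhydride acylation takes place at the free, acidic 7-OH (the 5-OH is hydrogen-bonded to the ketone) and leaves both epoxide centres intact.

**Step 8**
Reactants: 11 (2S,3R)-5-hydroxy-6-iodo-2,3-dimethyl-4-oxochroman-7-yl (2S,3R)-3-phenyloxirane-2-carboxylate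
Product: 12 (2S,3R,9S,10R)-5,9-dihydroxy-6-iodo-2,3-dimethyl-10-phenyl-2,3,9,10-tetrahydro-4H,8H-pyrano[2,3-f]chromene-4,8-dione
Conditions: BF3·OEt2 (20 mol %), CH2Cl2, −78 → −30 °C
Reagents that add atoms: none
Why: Lewis-acid epoxy-arene (intramolecular Friedel–Crafts) cyclisation: C8 of the chromanone, the only free ring carbon and para to the 5-OH, opens the epoxide at its benzylic carbon anti to the C–O bond, so the purchased C3 centre of 9 becomes C10 (R) with inversion while C9 is retained.

**Step 9**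
Reactants: 12 (2S,3R,9S,10R)-5,9-dihydroxy-6-iodo-2,3-dimethyl-10-phenyl-2,3,9,10-tetrahydro-4H,8H-pyrano[2,3-f]chromene-4,8-dione
Product: 13 (2S,3R,9S,10R)-5-hydroxy-6-iodo-2,3-dimethyl-4,8-dioxo-10-phenyl-2,3,9,10-tetrahydro-4H,8H-pyrano[2,3-f]chromen-9-yl acetate
Conditions: Ac2O (1.1 equiv), pyridine, CH2Cl2, 0 °C
Reagents that add atoms: acetic anhydride (CC(=O)OC(C)=O)
Why: Acetylation of the secondary alcohol (the chelated, iodine-flanked phenol reacts much more slowly) activates the α-oxygen for reductive removal.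

**Step 10**
Reactants: 13 (2S,3R,9S,10R)-5-hydroxy-6-iodo-2,3-dimethyl-4,8-dioxo-10-phenyl-2,3,9,10-tetrahydro-4H,8H-pyrano[2,3-f]chromen-9-yl acetate
Product: 14 (2S,3R,10R)-5-hydroxy-6-iodo-2,3-dimethyl-10-phenyl-2,3,9,10-tetrahydro-4H,8H-pyrano[2,3-f]chromene-4,8-dione
Conditions: SmI2 (2.5 equiv), THF–MeOH, −78 °C
Reagents that add atoms: none
Why: Samarium diiodide reductive cleavage of an α-acyloxy lactone removes the C9 oxygen via the samarium enolate; at −78 °C without additives C10, the aryl iodide and the chelated ketone are not touched.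

**Step 11**
Reactants: 15 (2R)-but-3-en-2-ol; 16 hex-5-en-2-one
Product: 17 (5E,7R)-7-hydroxyoct-5-en-2-one
Conditions: second-generation Grubbs catalyst (2 mol %), 16 (3 equiv), CH2Cl2, 40 °C
Reagents that add atoms: none
Why: Olefin cross-metathesis of a secondary allylic alcohol with a terminal alkene gives the E-allylic alcohol and does not touch the carbinol centre.

**Step 12**
Reactants: 17 (5E,7R)-7-hydroxyoct-5-en-2-one
Product: 19 ethyl (3R)-6-oxo-3-[(1E)-prop-1-en-1-yl]heptanoate, via ketene acetal 18 (not isolated)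
Conditions: MeC(OEt)3, EtCO2H (5 mol %), 140 °C, EtOH distilled off; then 1 M HCl, THF
Reagents that add atoms: triethyl orthoacetate (CC(OCC)(OCC)OCC)
Why: Johnson–Claisen rearrangement through a chair transition state with the carbinol methyl equatorial transfers the purchased carbinol chirality to the new C3 centre (R) and gives the E-propenyl group.

**Step 13**
Reactants: 19 ethyl (3R)-6-oxo-3-[(1E)-prop-1-en-1-yl]heptanoate
Product: 20 ethyl (3R)-3-(2-methylprop-1-en-1-yl)-6-oxoheptanoate
Conditions: second-generation Grubbs catalyst (5 mol %), 2-methylbut-2-ene (solvent), 40 °C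
Reagents that add atoms: 2-methylbut-2-ene (CC=C(C)C)
Why: Cross-metathesis with 2-methylbut-2-ene turns the propenyl into the 2-methylprop-1-enyl group; it is run while the molecule has no second alkene, so ring-closing metathesis cannot compete.

**Step 14**
Reactants: 20 ethyl (3R)-3-(2-methylprop-1-en-1-yl)-6-oxoheptanoate
Product: 21 ethyl (3R)-6-methyl-3-(2-methylprop-1-en-1-yl)hept-6-enoate
Conditions: Ph3PCH3Br, KOtBu, THF, 0 °C
Reagents that add atoms: methyltriphenylphosphonium bromide (C[P+](c1ccccc1)(c1ccccc1)c1ccccc1.[Br-])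
Why: Wittig methylenation of the methyl ketone, which is more electrophilic than the ester, installs the 1,1-disubstituted alkene.

**Step 15**
Reactants: 21 ethyl (3R)-6-methyl-3-(2-methylprop-1-en-1-yl)hept-6-enoate
Product: 22 (3R)-6-methyl-3-(2-methylprop-1-en-1-yl)hept-6-enoic acid
Conditions: LiOH, THF–H2O, 20 °C; then 1 M HCl
Reagents that add atoms: lithium hydroxide ([Li+].[OH-])
Why: Saponification; the stereocentre is β to the carboxyl group and cannot epimerise.

**Step 16**
Reactants: 22 (3R)-6-methyl-3-(2-methylprop-1-en-1-yl)hept-6-enoic acid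
Product: 24 (5S)-5-(iodomethyl)-2,7-dimethylocta-1,6-diene, via Barton ester 23 (not isolated)
Conditions: N-hydroxypyridine-2-thione, DCC, DMAP (cat.), CH2Cl2, dark, 0 °C; then CHI3 (3 equiv), hν (tungsten lamp), 20 °C
Reagents that add atoms: iodoform (IC(I)I)
Why: Barton decarboxylative iodination: visible-light homolysis of the thiohydroxamate ester, loss of CO2 and iodine-atom transfer from excess iodoform, which is faster than rearrangement of the homoallylic radical; the stereocentre is not involved.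

**Step 17**
Reactants: 14 (2S,3R,10R)-5-hydroxy-6-iodo-2,3-dimethyl-10-phenyl-2,3,9,10-tetrahydro-4H,8H-pyrano[2,3-f]chromene-4,8-dione; 24 (5S)-5-(iodomethyl)-2,7-dimethylocta-1,6-diene
Product: 27 (2S,3R,10R)-5-hydroxy-2,3-dimethyl-6-[(2R)-5-methyl-2-(2-methylprop-1-en-1-yl)hex-5-en-1-yl]-10-phenyl-2,3,9,10-tetrahydro-4H,8H-pyrano[2,3-f]chromene-4,8-dione, via alkyllithium 25 (not isolated), via lithium alkylmethoxyborate 26 (not isolated)
Conditions: 24, t-BuLi (2.1 equiv), Et2O, −78 °C; B-methoxy-9-BBN, THF, −78 → 20 °C; then 14, Pd(dppf)Cl2 (5 mol %), K3PO4 (3 M aq), DMF, 20 → 45 °C; AcOH work-up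
Reagents that add atoms: none
Why: B-alkyl Suzuki–Miyaura coupling of the alkyl(methoxy)borate with the aryl iodide forms the C6–CH2 bond without touching any stereocentre; the 5-phenoxide present under the basic conditions protects C3 from enolisation.

**Step 18**
Reactants: 27 (2S,3R,10R)-5-hydroxy-2,3-dimethyl-6-[(2R)-5-methyl-2-(2-methylprop-1-en-1-yl)hex-5-en-1-yl]-10-phenyl-2,3,9,10-tetrahydro-4H,8H-pyrano[2,3-f]chromene-4,8-dione; 28 3-methylbut-2-en-1-ol
Product: 29 3-methylbut-2-en-1-yl (3R)-3-{(2S,3R)-5,7-dihydroxy-2,3-dimethyl-6-[(2R)-5-methyl-2-(2-methylprop-1-en-1-yl)hex-5-en-1-yl]-4-oxochroman-8-yl}-3-phenylpropanoate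
Conditions: 28 (5 equiv), Et3N, DMAP (10 mol %), THF, 40 °C
Reagents that add atoms: none
Why: Transesterification: the activated aryl lactone is opened by prenol under nucleophilic catalysis, which frees the 7-OH and places the prenyl group on the carboxylate attached to C10.

**Step 19**
Reactants: 29 3-methylbut-2-en-1-yl (3R)-3-{(2S,3R)-5,7-dihydroxy-2,3-dimethyl-6-[(2R)-5-methyl-2-(2-methylprop-1-en-1-yl)hex-5-en-1-yl]-4-oxochroman-8-yl}-3-phenylpropanoate
Product: 30 (3R)-3-{(2S,3R,6S)-4-hydroxy-2,3-dimethyl-6-(3-methylbut-2-en-1-yl)-6-[(2R)-5-methyl-2-(2-methylprop-1-en-1-yl)hex-5-en-1-yl]-5,7-dioxo-3,5,6,7-tetrahydro-2H-chromen-8-yl}-3-phenylpropanoic acid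
Conditions: Pd(PPh3)4 (5 mol %), degassed toluene (0.02 M), 0 → 25 °C
Reagents that add atoms: none
Why: Proposed new method: oxidative addition of zerovalent palladium into the substrate's own prenyl ester gives an (η3-prenyl)palladium carboxylate whose carboxylate is still bound to C10, so the allyl unit is held on the ring face syn to the CH2CO2 arm (to reach C6 the arm must lie on the O7 side, and allylic 1,3-strain then puts the benzylic H in the ring plane next to O1), and outer-sphere attack by C6 at the unsubstituted allyl terminus, with the carboxylate taking up the phenolic proton, delivers prenyl to that face only, which sets C6 (S) from the purchased C10 centre, dearomatises ring A and releases the free acid in a net isomerisation; the closest known reactions are the intermolecular Tsuji–Trost dearomative allylation and prenylation of acylphloroglucinols with allyl carbonates and palladium-catalysed allyl transfer from allyl esters, neither of which uses a substrate-bound carboxylate leaving group for facial delivery.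

**Compound list**

1 | methyl (3R)-3-hydroxybutanoate | C[C@@H](O)CC(=O)OC | starting material
2 | methyl (2R,3R)-3-hydroxy-2-methylbutanoate | C[C@@H](O)[C@@H](C)C(=O)OC | intermediate
3 | (2R,3R)-3-hydroxy-2-methylbutanoic acid | C[C@@H](O)[C@@H](C)C(=O)O | intermediate
4 | benzene-1,3,5-triol (phloroglucinol) | Oc1cc(O)cc(O)c1 | starting material
5 | 3,5-dihydroxyphenyl (2R,3R)-3-hydroxy-2-methylbutanoate | C[C@@H](O)[C@@H](C)C(=O)Oc1cc(O)cc(O)c1 | intermediate
6 | (2R,3R)-3-hydroxy-2-methyl-1-(2,4,6-trihydroxyphenyl)butan-1-one | C[C@@H](O)[C@@H](C)C(=O)c1c(O)cc(O)cc1O | intermediate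
7 | (2R,3R)-3-hydroxy-2-methyl-1-(2,4,6-trihydroxy-3-iodophenyl)butan-1-one | C[C@@H](O)[C@@H](C)C(=O)c1c(O)cc(O)c(I)c1O | intermediate
8 | (2S,3R)-5,7-dihydroxy-6-iodo-2,3-dimethylchroman-4-one | C[C@@H]1Oc2cc(O)c(I)c(O)c2C(=O)[C@@H]1C | intermediate
9 | potassium (2S,3R)-3-phenyloxirane-2-carboxylate | [K+].[O-]C(=O)[C@H]1O[C@@H]1c1ccccc1 | starting material
10 | (2S,3R)-3-phenyloxirane-2-carboxylic pivalic anhydride | CC(C)(C)C(=O)OC(=O)[C@H]1O[C@@H]1c1ccccc1 | intermediate (not isolated)
11 | (2S,3R)-5-hydroxy-6-iodo-2,3-dimethyl-4-oxochroman-7-yl (2S,3R)-3-phenyloxirane-2-carboxylate | C[C@@H]1Oc2cc(OC(=O)[C@H]3O[C@@H]3c4ccccc4)c(I)c(O)c2C(=O)[C@@H]1C | intermediate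
12 | (2S,3R,9S,10R)-5,9-dihydroxy-6-iodo-2,3-dimethyl-10-phenyl-2,3,9,10-tetrahydro-4H,8H-pyrano[2,3-f]chromene-4,8-dione | C[C@@H]1Oc2c3[C@@H](c4ccccc4)[C@H](O)C(=O)Oc3c(I)c(O)c2C(=O)[C@@H]1C | intermediate
13 | (2S,3R,9S,10R)-5-hydroxy-6-iodo-2,3-dimethyl-4,8-dioxo-10-phenyl-2,3,9,10-tetrahydro-4H,8H-pyrano[2,3-f]chromen-9-yl acetate | C[C@@H]1Oc2c3[C@@H](c4ccccc4)[C@H](OC(C)=O)C(=O)Oc3c(I)c(O)c2C(=O)[C@@H]1C | intermediate
14 | (2S,3R,10R)-5-hydroxy-6-iodo-2,3-dimethyl-10-phenyl-2,3,9,10-tetrahydro-4H,8H-pyrano[2,3-f]chromene-4,8-dione | C[C@@H]1Oc2c3[C@@H](c4ccccc4)CC(=O)Oc3c(I)c(O)c2C(=O)[C@@H]1C | intermediate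
15 | (2R)-but-3-en-2-ol | C[C@@H](O)C=C | starting material
16 | hex-5-en-2-one | CC(=O)CCC=C | starting material
17 | (5E,7R)-7-hydroxyoct-5-en-2-one | C[C@@H](O)/C=C/CCC(C)=O | intermediate
18 | (5E,7R)-7-[(1-ethoxyethenyl)oxy]oct-5-en-2-one | C=C(OCC)O[C@H](C)/C=C/CCC(C)=O | intermediate (not isolated)
19 | ethyl (3R)-6-oxo-3-[(1E)-prop-1-en-1-yl]heptanoate | CCOC(=O)C[C@H](/C=C/C)CCC(C)=O | intermediate
20 | ethyl (3R)-3-(2-methylprop-1-en-1-yl)-6-oxoheptanoate | CCOC(=O)C[C@H](C=C(C)C)CCC(C)=O | intermediate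
21 | ethyl (3R)-6-methyl-3-(2-methylprop-1-en-1-yl)hept-6-enoate | CCOC(=O)C[C@H](C=C(C)C)CCC(C)=C | intermediate
22 | (3R)-6-methyl-3-(2-methylprop-1-en-1-yl)hept-6-enoic acid | OC(=O)C[C@H](C=C(C)C)CCC(C)=C | intermediate
23 | 2-thioxopyridin-1(2H)-yl (3R)-6-methyl-3-(2-methylprop-1-en-1-yl)hept-6-enoate | O=C(C[C@H](C=C(C)C)CCC(C)=C)ON1C=CC=CC1=S | intermediate (not isolated)
24 | (5S)-5-(iodomethyl)-2,7-dimethylocta-1,6-diene | IC[C@H](C=C(C)C)CCC(C)=C | intermediate
25 | [(2S)-5-methyl-2-(2-methylprop-1-en-1-yl)hex-5-en-1-yl]lithium | [Li]C[C@H](C=C(C)C)CCC(C)=C | intermediate (not isolated)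
26 | lithium 9-methoxy-9-[(2S)-5-methyl-2-(2-methylprop-1-en-1-yl)hex-5-en-1-yl]-9-boranuidabicyclo[3.3.1]nonane | [Li+].CO[B-]1(C[C@H](C=C(C)C)CCC(C)=C)C2CCCC1CCC2 | intermediate (not isolated)
27 | (2S,3R,10R)-5-hydroxy-2,3-dimethyl-6-[(2R)-5-methyl-2-(2-methylprop-1-en-1-yl)hex-5-en-1-yl]-10-phenyl-2,3,9,10-tetrahydro-4H,8H-pyrano[2,3-f]chromene-4,8-dione | C[C@@H]1Oc2c3[C@@H](c4ccccc4)CC(=O)Oc3c(C[C@H](C=C(C)C)CCC(C)=C)c(O)c2C(=O)[C@@H]1C | intermediate
28 | 3-methylbut-2-en-1-ol | CC(C)=CCO | starting material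
29 | 3-methylbut-2-en-1-yl (3R)-3-{(2S,3R)-5,7-dihydroxy-2,3-dimethyl-6-[(2R)-5-methyl-2-(2-methylprop-1-en-1-yl)hex-5-en-1-yl]-4-oxochroman-8-yl}-3-phenylpropanoate | C[C@@H]1Oc2c([C@H](CC(=O)OCC=C(C)C)c3ccccc3)c(O)c(C[C@H](C=C(C)C)CCC(C)=C)c(O)c2C(=O)[C@@H]1C | intermediate
30 | (3R)-3-{(2S,3R,6S)-4-hydroxy-2,3-dimethyl-6-(3-methylbut-2-en-1-yl)-6-[(2R)-5-methyl-2-(2-methylprop-1-en-1-yl)hex-5-en-1-yl]-5,7-dioxo-3,5,6,7-tetrahydro-2H-chromen-8-yl}-3-phenylpropanoic acid | C=C(C)CC[C@@H](C=C(C)C)C[C@@]1(CC=C(C)C)C(=O)C2=C(O)[C@H](C)[C@H](C)OC2=C([C@H](CC(=O)O)c2ccccc2)C1=O | target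

**Step count and risks**

Total: 19 steps. Longest linear sequence: 13 steps (1 → 2 → 3 → 5 → 6 → 7 → 8 → 11 → 12 → 13 → 14 → 27 → 29 → 30); the side-chain branch (15 → 24) is 6 steps and joins at step 17.

The step most likely to fail is step 19, the proposed tethered prenyl transfer. If the prenylpalladium species separates from the carboxylate, or transfers between molecules, the result would be the C6 epimer, O-prenyl ethers or the reverse-prenyl isomer. The fallback uses known chemistry and sets out from lactone 27. Aqueous KOH opens the lactone and forms the phenoxide–carboxylate, and prenyl bromide at 0 °C followed by acidification carries out the classical base-mediated dearomative C-prenylation of an acylphloroglucinol-type phenolate. This comes back to the route at 30, but with no facial control, so 30 is formed together with the C6 epimer of 30 F1 and must be separated by preparative HPLC.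

The second is step 17, the B-alkyl Suzuki coupling. The iodide is flanked by two oxygen substituents and carries a free phenol, so protodeiodination and slow transmetalation are the likely problems, and the lactone is opened by the aqueous base. The fallback sets out from aryl iodide 14 and acid 22 (step 16 is then skipped). It is a decarboxylative sp3–sp2 coupling under dual nickel–photoredox catalysis (NiCl2·glyme, 4,4'-di-tert-butyl-2,2'-bipyridine, Ir[dF(CF3)ppy]2(dtbbpy)PF6, Cs2CO3, DMF, blue LED), and it comes back at 27 and makes no new compound (none F0). Its own weakness is that the primary homoallylic radical may rearrange before nickel captures it.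

The third is step 6, the Mitsunobu closure of ring B. It could close onto the iodine-flanked hydroxyl, or dehydrate the β-hydroxy ketone. The fallback sets out from ketone 6 and changes the order. Mitsunobu closure of the non-iodinated triol, whose two ortho hydroxyls are equivalent, gives (2S,3R)-5,7-dihydroxy-2,3-dimethylchroman-4-one F2 with no regiochemical question. Iodination with N-iodosuccinimide then gives 8 after removal of the 8-iodo isomer, and the route is rejoined at 8.

**Further compounds**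

F1 | step 19 | (3R)-3-{(2S,3R,6R)-4-hydroxy-2,3-dimethyl-6-(3-methylbut-2-en-1-yl)-6-[(2R)-5-methyl-2-(2-methylprop-1-en-1-yl)hex-5-en-1-yl]-5,7-dioxo-3,5,6,7-tetrahydro-2H-chromen-8-yl}-3-phenylpropanoic acid | C=C(C)CC[C@@H](C=C(C)C)C[C@]1(CC=C(C)C)C(=O)C2=C(O)[C@H](C)[C@H](C)OC2=C([C@H](CC(=O)O)c2ccccc2)C1=O
F0 | step 17 | none | none
F2 | step 6 | (2S,3R)-5,7-dihydroxy-2,3-dimethylchroman-4-one | C[C@@H]1Oc2cc(O)cc(O)c2C(=O)[C@@H]1C
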